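**Plan**

- Retrosynthesis: the N–H pyrrole is traced back to its N-tosyl 2,5-dihydro form (N–S bond and C2–H restored). The ring C3=C4 bond is then cut by olefin metathesis to an acyclic N-allyl diene.
- The diene is cut at N–S and O–CH3, then at C2–C3 and C2–N in one three-component operation (alkenylboronic acid, glyoxylic acid, allylamine). The alkenylboron unit is cut at C–B and at the allylic C–C bond, leading to a C22 Grignard reagent and 2,3-dibromopropene.
- Enabling feature: in the pyrrole ring the C3–C4 bond links the tricosyl-bearing C3 to the unsubstituted C4–H. C3 can therefore be carried as a 1,1-disubstituted alkene on the carbon next to the amino-ester carbon C2, and C4–C5 as an allyl group on N1. The C2–H alpha to the ester later allows aromatisation without an oxidant.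
- Forward order: the chain is joined first (C22 + C3), then boron is introduced, then the amino acid, ester and sulfonamide are built. The only ring arises in the metathesis step and is aromatised by loss of sulfinate.
- Stereochemistry: the target has no stereocentre; C2 is formed as a racemate and is flattened in the last step.

Key step: step 6

Remark: glyoxylic acid is taken as its commercial monohydrate, and compounds 11 to 14 are handled as racemates because their single stereocentre is destroyed in step 7.

**Route**

Step 1
Reactants: 1 1-bromodocosane; 2 2,3-dibromopropene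
Product: 4 2-bromopentacos-1-ene, via docosylmagnesium bromide 3 (not isolated)
Conditions: Mg turnings, THF, 55 °C; then 2 (1.3 equiv), CuI (5 mol %), THF, −10 °C to rt
Reagents that add atoms: none
Why: Copper-catalysed allylic substitution of a Grignard reagent on 2,3-dibromopropene is a standard entry to 2-bromo-1-alkenes; direct and allylically transposed attack give the same product, and the vinylic bromide should stay untouched.

Step 2
Reactants: 4 2-bromopentacos-1-ene
Product: 7 pentacos-1-en-2-ylboronic acid, via pentacos-1-en-2-ylmagnesium bromide 5 (not isolated), via diisopropyl pentacos-1-en-2-ylboronate 6 (not isolated)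
Conditions: Mg turnings, THF, 60 °C; then B(OiPr)3, THF, −40 °C to rt; then 1 M HCl
Reagents that add atoms: triisopropyl borate, CC(C)OB(OC(C)C)OC(C)C; water, O
Why: Magnesium insertion into the vinylic C–Br bond followed by trapping with a hindered borate (Grignard borylation) should stop at single transfer, and acid hydrolysis frees the boronic acid.

Step 3
Reactants: 7 pentacos-1-en-2-ylboronic acid; 8 allylamine; 9 glyoxylic acid (monohydrate)
Product: 11 rac-2-(allylamino)-3-methylidenehexacosanoic acid, via 2-(allylimino)acetic acid 10 (not isolated)
Conditions: CH2Cl2/HFIP (9:1), rt to 40 °C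
Reagents that add atoms: none
Why: In this Petasis borono-Mannich reaction the amine and aldehyde condense, the carboxylate binds boron and the alkenyl group migrates intramolecularly to the iminium carbon; primary allylamine and alpha-substituted alkenylboronic acids are both known partners, and C2 forms as a racemate because nothing chiral is present.

Step 4
Reactants: 11 rac-2-(allylamino)-3-methylidenehexacosanoic acid
Product: 12 rac-methyl 2-(allylamino)-3-methylidenehexacosanoate
Conditions: TMSCHN2 (2 M in hexanes), toluene/MeOH (3:1), 0 °C to rt
Reagents that add atoms: (trimethylsilyl)diazomethane, C[Si](C)(C)C=[N+]=[N-]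
Why: O-Methylation of the carboxylic acid with (trimethylsilyl)diazomethane in methanol is near-neutral, so the secondary amine should stay unalkylated and the beta,gamma-alkene out of conjugation.

Step 5
Reactants: 12 rac-methyl 2-(allylamino)-3-methylidenehexacosanoate
Product: 13 rac-methyl 2-[allyl(p-tolylsulfonyl)amino]-3-methylidenehexacosanoate
Conditions: TsCl (1.5 equiv), Et3N, DMAP (0.2 equiv), CH2Cl2, rt to 40 °C
Reagents that add atoms: p-toluenesulfonyl chloride, Cc1ccc(cc1)S(=O)(=O)Cl
Why: DMAP-catalysed N-sulfonylation of the secondary amine; triethylamine is too weak to deprotonate C2, so the alkene should not migrate.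

Step 6
Reactants: 13 rac-methyl 2-[allyl(p-tolylsulfonyl)amino]-3-methylidenehexacosanoate
Product: 14 rac-methyl 1-tosyl-3-tricosyl-2,5-dihydro-1H-pyrrole-2-carboxylate
Conditions: second-generation Grubbs catalyst RuCl2(=CHPh)(PCy3)(H2IMes) (5 mol %), CH2Cl2 (0.01 M), 40 °C
Reagents that add atoms: none
Why: The ruthenium benzylidene should first exchange with the unhindered N-allyl alkene; the new alkylidene then adds across the 1,1-disubstituted alkene in a [2+2] step, and cycloreversion of the ruthenacyclobutane forms the C3=C4 bond, with ethylene as the only by-product. The closest known reaction type is ring-closing metathesis of N-sulfonyl N-allyl (2-substituted allyl)amines and of N-allyl vinylglycine derivatives to 3-pyrrolines. The one ring closes as a five-membered 2,5-dihydropyrrole by joining the internal carbon of the allyl group to the substituted alkene carbon, so the tricosyl group ends on C3 and C4 carries only hydrogen. No stereocentre is created; the C2 centre is a spectator and stays racemic. The step needs cyclisation to win over intermolecular cross-metathesis, which dilution, the fast five-ring closure and the reluctance of the 1,1-disubstituted alkene to dimerise should secure. The sulfonyl group keeps nitrogen from binding ruthenium, and the position of the new double bond is fixed by the two alkene termini.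

Step 7
Reactants: 14 rac-methyl 1-tosyl-3-tricosyl-2,5-dihydro-1H-pyrrole-2-carboxylate
Product: 16 methyl 3-tricosyl-1H-pyrrole-2-carboxylate (CNP0310694.0), via methyl 4-tricosyl-2H-pyrrole-5-carboxylate 15 (not isolated)
Conditions: NaOMe (2.5 equiv), MeOH/THF (1:1), 50 °C; then 1 M HCl
Reagents that add atoms: none
Why: Methoxide removes the C2 proton (alpha to the ester and allylic), the carbanion expels p-toluenesulfinate from nitrogen (E1cB elimination) and the 2H-pyrrole tautomerises to the aromatic 1H-pyrrole; the alkoxide matches the methyl ester, so ester exchange is harmless, and the C2 stereocentre disappears.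

**Compound list**

1 | 1-bromodocosane | CCCCCCCCCCCCCCCCCCCCCCBr | starting material
2 | 2,3-dibromopropene | C=C(Br)CBr | starting material
3 | docosylmagnesium bromide | CCCCCCCCCCCCCCCCCCCCCC[Mg]Br | intermediate
4 | 2-bromopentacos-1-ene | CCCCCCCCCCCCCCCCCCCCCCCC(Br)=C | intermediate
5 | pentacos-1-en-2-ylmagnesium bromide | CCCCCCCCCCCCCCCCCCCCCCCC([Mg]Br)=C | intermediate
6 | diisopropyl pentacos-1-en-2-ylboronate | CCCCCCCCCCCCCCCCCCCCCCCC(=C)B(OC(C)C)OC(C)C | intermediate
7 | pentacos-1-en-2-ylboronic acid | CCCCCCCCCCCCCCCCCCCCCCCC(=C)B(O)O | intermediate
8 | allylamine | C=CCN | starting material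
9 | glyoxylic acid (used as monohydrate) | O=CC(=O)O | starting material
10 | 2-(allylimino)acetic acid | C=CCN=CC(=O)O | intermediate
11 | rac-2-(allylamino)-3-methylidenehexacosanoic acid | CCCCCCCCCCCCCCCCCCCCCCCC(=C)C(NCC=C)C(=O)O | intermediate
12 | rac-methyl 2-(allylamino)-3-methylidenehexacosanoate | CCCCCCCCCCCCCCCCCCCCCCCC(=C)C(NCC=C)C(=O)OC | intermediate
13 | rac-methyl 2-[allyl(p-tolylsulfonyl)amino]-3-methylidenehexacosanoate | CCCCCCCCCCCCCCCCCCCCCCCC(=C)C(C(=O)OC)N(CC=C)S(=O)(=O)c1ccc(C)cc1 | intermediate
14 | rac-methyl 1-tosyl-3-tricosyl-2,5-dihydro-1H-pyrrole-2-carboxylate | CCCCCCCCCCCCCCCCCCCCCCCC1=CCN(S(=O)(=O)c2ccc(C)cc2)C1C(=O)OC | intermediate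
15 | methyl 4-tricosyl-2H-pyrrole-5-carboxylate | CCCCCCCCCCCCCCCCCCCCCCCC1=CCN=C1C(=O)OC | intermediate
16 | methyl 3-tricosyl-1H-pyrrole-2-carboxylate | CCCCCCCCCCCCCCCCCCCCCCCc1cc[nH]c1C(=O)OC | target

**Count**

Total step count: 7. Longest linear sequence: 7 steps (1 to 16).

**Steps most likely to fail**

Step 3 (three-component amino acid assembly). Transfer of the alpha-branched alkenyl group from boron may be slow, and the primary amine may undergo a second Mannich alkylation; the waxy boronic acid may also stay out of solution. The fallback sets out from 4 and forms the C2–C3 bond with an organomagnesium reagent and the C2–N bond by substitution. Grignard reagent 5, made as in step 2, would be added at −78 °C to excess methyl glyoxylate in THF to give racemic methyl 2-hydroxy-3-methylidenehexacosanoate F1. The alcohol would be converted with Tf2O and 2,6-lutidine in CH2Cl2 at −78 °C into methyl 3-methylidene-2-(trifluoromethylsulfonyloxy)hexacosanoate F2. This would be treated in the same flask with allylamine; SN2 displacement alpha to the ester comes back to the route at 12.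

Step 5 (N-sulfonylation). Sulfonyl transfer to the hindered secondary nitrogen may be slow enough that hydrolysis of the sulfonyl chloride and base-induced alkene migration compete. The fallback reverses the order of N-substitution and sets out from 7. Methyl glyoxylate and p-toluenesulfonyl isocyanate would be heated in toluene to give, with loss of CO2, methyl 2-(tosylimino)acetate F3. Boronic acid 7 would add to this imine under catalysis by [Rh(cod)(MeCN)2]BF4 in dioxane at 60 °C to give racemic methyl 2-(tosylamino)-3-methylidenehexacosanoate F4. Allyl bromide and K2CO3 in DMF at rt would then alkylate the sulfonamide nitrogen and return to the route at 13.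

Step 7 (sulfinate loss and aromatisation). Expulsion of sulfinate from the C2 carbanion may lag behind reprotonation and double-bond migration, or ester cleavage by adventitious hydroxide may intervene, leaving the ring non-aromatic. The fallback sets out from 14 and aromatises by oxidation before the N–S bond is broken. DDQ in toluene at 90 °C would dehydrogenate the dihydropyrrole to methyl 1-tosyl-3-tricosyl-1H-pyrrole-2-carboxylate F5. Cs2CO3 in THF/MeOH at rt would then cleave the sulfonamide by attack of methoxide on sulfur, with the pyrrolide as leaving group, and arrive at 16.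

**Further compounds**

F1 | step 3 | rac-methyl 2-hydroxy-3-methylidenehexacosanoate | CCCCCCCCCCCCCCCCCCCCCCCC(=C)C(O)C(=O)OC
F2 | step 3 | rac-methyl 3-methylidene-2-(trifluoromethylsulfonyloxy)hexacosanoate | CCCCCCCCCCCCCCCCCCCCCCCC(=C)C(OS(=O)(=O)C(F)(F)F)C(=O)OC
F3 | step 5 | methyl 2-(tosylimino)acetate | COC(=O)C=NS(=O)(=O)c1ccc(C)cc1
F4 | step 5 | rac-methyl 2-(tosylamino)-3-methylidenehexacosanoate | CCCCCCCCCCCCCCCCCCCCCCCC(=C)C(NS(=O)(=O)c1ccc(C)cc1)C(=O)OC
F5 | step 7 | methyl 1-tosyl-3-tricosyl-1H-pyrrole-2-carboxylate | CCCCCCCCCCCCCCCCCCCCCCCc1ccn(S(=O)(=O)c2ccc(C)cc2)c1C(=O)OC
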